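## The problem

Atom labels used throughout: C1 (CH–O-senecioate), C2 (CH2), C3 (CH–O-isovalerate), C4 (CMe2), C5 (cyclobutane CH next to C4), C6 (cyclobutane CH next to the carbonyl), C7 (C=O), C8 (=CH), C9 (=C–CH3), C10 (cyclobutane CH next to C9), C11 (quaternary C–CH3 bonded to C1). "Upper face" of the cyclobutane is the face that carries the C7–C8–C9 bridge; "lower face" is the opposite one.

The target 28 is a cyclobutane (C5, C6, C10, C11) bridged twice. C6 and C10 are joined on the upper face by the enone unit C7–C8–C9. C5 and C11 are joined on the lower face by C1–C2–C3–C4. A bicyclo[3.1.1]heptenone and a bicyclo[4.1.1]octane therefore share the four-membered ring. C5, C6 and C10 are locked to one another by the bridging, so one chiral-pool centre (C6) fixes them. The orientation of CH3 versus C1 on C11 must be decided when that quaternary carbon is made. C1 and C3 carry trans oxygens on a bridge whose two faces are flanked by C6–H and C10–H and are nearly mirror images. The cage therefore cannot dictate C1; it needs reagent control, after which C3 can be relayed from C1 across the ring. Sensitive points: a cation on a carbon attached to the cyclobutane triggers Wagner–Meerwein shifts; a cyclobutanol with a β-carbonyl fragments by retro-aldol; the two hindered hydroxyls must receive two different acyl groups; the senecioate is prone to deconjugation under basic acylation. The enabling feature is that C4 sits between the carbinol carbon C3 and the cyclobutane methine C5. That is the arrangement left behind when, in a six-membered carbinol ring (C11–C1–C2–C3–C5 plus C6 or C10), C5 shifts from C3 to an exocyclic CMe2 cation. The seven-membered ring then need not be closed end to end, and C4 need not be made by alkylation.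

## Retrosynthesis

**Esters and C3.** The isovalerate C–O bond of 28 is cut to the hydroxy senecioate 26 and the acid chloride 27. The senecioate C–O bond and the C3–H bond of 26 are cut together to the β-hydroxy ketone 24 and the unsaturated aldehyde 25 (Evans–Tishchenko). Both hydroxyls are neopentylic, so selective acylation of a diol is not credible. The redox esterification places the acyl group on O1, delivers hydride to C3 on the face of O1 (trans diol) and avoids base-mediated senecioylation. 24 comes from the silyl ether 23.

**Seven-membered ring (key cut).** In 23 the C4–C5 bond is cut and C5 is reconnected to C3, giving the six-membered carbinol 22 with an exocyclic 2-hydroxyprop-2-yl group. The neighbouring cuts (C1–C2 or C2–C3) would require a seven-membered aldol across the cyclobutane and a CMe2 carbon made by alkylation. 22 has a six-membered ring and no quaternary ring carbon besides C11. The forward step needs ionisation only at C4 and migration of C5 rather than C2. The ring oxygen is therefore carried as a trimethylsilyl ether and the enone is installed beforehand.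

**Side chain of 22.** The C7 carbonyl is cut back to the alkene 21 (allylic oxidation), the C4–O bond to the isopropenyl compound 20 (hydration), and the C3–C4 bond to ketone 17 plus the propenyl unit of 18. The order is fixed by chemoselectivity: the organolithium must not meet the enone, and the oxidant must not meet the isopropenyl group.

**C1 oxygen.** The C1–O bond of 17 (via 16) is cut to the enone 14. A direct aldol would set C1 without control because the pocket is symmetric. Ligand-controlled conjugate borylation on 14 lets the catalyst choose the face.

**Six-membered ring.** The C1=C2 bond of 14 is cut to the keto aldehyde 11 (aldol condensation). The acetyl group makes C5 epimerisable, so the arm can move to the lower face, where alone it can cyclise. 11 is a bicyclic compound with four stereocentres.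

**Oxidation level and bridgehead oxygen.** 11 comes from diol 10. 10 comes from the bridgehead alcohol 6 through silylation (7), oxalate formation (8), radical deoxygenation (9) and desilylation. The C10–O bond must go before any carbonyl is unveiled.

**Cyclobutane and arm.** The C10–C11 bond of 6 is cut to the epoxy ketone 5 (radical 4-exo closure by trivalent titanium). 5 comes from 4, and 4 from (R)-carvone 1 and acetaldehyde 2 by α′-aldol addition. C6 comes from the chiral pool.

## Roads not taken

**Alternative 1:** The cyclobutane is closed by the same titanium radical reaction, but the CMe2 carbon is already attached to the α′ carbon of 1 as a 2-methylbut-3-en-2-yl group, giving A1. The seven-membered ring is closed afterwards between the vinyl and hydroxymethyl termini.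
- Merits: the gem-dimethyl carbon is present from the start, there is no cationic step next to the cyclobutane, and no hydration step is needed.
- Weak points: a tertiary allyl group cannot be put on an enolate directly. It must sit cis to the radical-bearing group, whereas kinetic α′-functionalisation gives trans. With no carbonyl on the arm, C5 cannot be corrected after closure. The closure must tolerate an axial quaternary arm. A seven-membered ring must then be closed across the cyclobutane.
- Comparison: this road is better at avoiding carbocations. The chosen plan offers an epimerisable acetyl arm, a six-membered aldol closure and a ring enlargement that needs no end-to-end cyclisation.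

**Alternative 2:** The C5–C6 bond is made by Wolff contraction of a diazoketone in a bicyclo[4.2.1]nonanone, giving the ester A2.
- Merits: no bridgehead oxygen has to be removed, the four-membered ring comes from a reliable photochemical contraction, and the C1 and C3 oxygens are differentiated early.
- Weak points: the contraction substrate has two quaternary carbons and four stereocentres and no evident chiral-pool entry. Diazo transfer is required beside a neopentyl centre. The ester and masked acetyl group must still be turned into the methyl-substituted enone over several steps.
- Comparison: it is better in protecting-group logic and has no deoxygenation. The chosen plan is shorter from 1 and makes both strained rings by steps with close mechanistic precedent.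

**Alternative 3:** The C2–C3 bond and the seven-membered ring are formed by an aldol addition of a methyl ketone on C11 to an aldehyde on C4. A Tishchenko hydride transfer follows, giving A3 with the isovalerate in place.
- Merits: ring, both carbinol centres (relative anti) and one ester arise in one operation. The endgame is shorter than in the chosen plan.
- Weak points: the aldol joins two neopentyl centres in a seven-membered ring and is reversible. The absolute sense at C3 has no control element in the symmetric pocket. The CMe2–CHO arm must be built cis on C5 by alkylation. Allylic oxidation comes last with both esters present.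
- Comparison: this road is better in endgame economy. The chosen plan borrows its idea as an Evans–Tishchenko reduction of 24, and adds ligand control of C1 and an easier six-membered closure.

Key step: step 15

Remarks on the chemistry:
- The minor carbinol epimer from step 1 and both epoxide epimers of 5 are carried forward, because these centres are erased in steps 8 and 3.
- In step 3 the titanoxymethyl group is taken to end cis to the new bridgehead alkoxide (lower face); the fallback for step 3 covers the opposite outcome.
- In step 10 the Josiphos antipode that places boron on the C1 face next to C6–H is selected in a first run; both antipodes are commercial.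

## Route

Step 1
Reactants: 1 (R)-(−)-carvone; 2 acetaldehyde
Product: 4 (5R,6R)-6-[(1R)-1-(triethylsilyloxy)ethyl]carvone (arm trans to isopropenyl), via lithium aldolate 3 (not isolated)
Conditions: LDA, THF, −78 °C; 2; then TESOTf, −78 °C to 0 °C
Reagents that add atoms: triethylsilyl trifluoromethanesulfonate, CC[Si](CC)(CC)OS(=O)(=O)C(F)(F)F
Why: Kinetic α′-deprotonation gives the cross-conjugated lithium enolate, whose aldol addition (Zimmerman–Traxler, anti) occurs trans to the isopropenyl group. The aldolate is capped in the flask because a free β-hydroxyl would later open the epoxide to a cyclic ether.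

Step 2
Reactants: 4
Product: 5 the 8,9-epoxide of 4 (both epimers at the epoxide carbon)
Conditions: mCPBA, CH2Cl2, 0 °C
Reagents that add atoms: 3-chloroperbenzoic acid, OOC(=O)c1cccc(Cl)c1
Why: Prilezhaev epoxidation takes the electron-rich 1,1-disubstituted alkene and leaves the enone alkene. The epimer mixture is harmless because this carbon becomes a planar radical.

Step 3
Reactants: 5
Product: 6 bicyclo[3.1.1]hept-2-ene diol: bridgehead C10–OH, C11 with CH3 (upper) and CH2OH (lower), C5 with the 1-(triethylsilyloxy)ethyl arm (upper)
Conditions: Cp2TiCl2, Zn dust, THF, rt (slow addition of 5); aq. NaH2PO4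
Reagents that add atoms: none
Why: Cp2TiCl (trivalent titanium) opens the epoxide to the tertiary β-titanoxy radical (Nugent–RajanBabu opening), which adds 4-exo to the titanium-activated ring ketone, the known cyclobutanol closure of carvone 8,9-epoxides. C10 is fixed by the bridging; at C11 the titanoxymethyl group is expected cis to the new alkoxide (both oxygens held on the titanium-bridged face), leaving methyl over the alkene.

Step 4
Reactants: 6
Product: 7 bis(triethylsilyl) ether of 6 with free bridgehead hydroxyl
Conditions: TESCl, imidazole, CH2Cl2, 0 °C
Reagents that add atoms: chlorotriethylsilane, CC[Si](Cl)(CC)CC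
Why: Standard silylation; the primary hydroxyl reacts and the tertiary bridgehead hydroxyl does not under these conditions.

Step 5
Reactants: 7
Product: 8 bridgehead methyl oxalate of 7
Conditions: ClCOCO2Me, DMAP, pyridine, CH2Cl2, 0 °C to rt
Reagents that add atoms: methyl chlorooxoacetate, COC(=O)C(Cl)=O
Why: DMAP-catalysed acylation of the only free hydroxyl; a bridgehead ester cannot eliminate.

Step 6
Reactants: 8
Product: 9 deoxygenated bis(triethylsilyl) ether (C10–H)
Conditions: Bu3SnH, AIBN, toluene, 110 °C
Reagents that add atoms: none
Why: Barton–McCombie-type radical deoxygenation through the tertiary methyl oxalate, known for bridgehead tertiary alcohols next to alkenes. The bridgehead radical is a cyclobutyl (not cyclobutylcarbinyl) radical orthogonal to the alkene, so it abstracts hydrogen before it can open; configuration at C10 is dictated by the ring.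

Step 7
Reactants: 9
Product: 10 diol (primary hydroxyl on C11 arm, secondary hydroxyl on C5 arm)
Conditions: TBAF, THF, rt
Reagents that add atoms: none
Why: Fluoride cleavage of both triethylsilyl ethers under non-acidic conditions that spare the pinene-type alkene.

Step 8
Reactants: 10
Product: 11 keto aldehyde (acetyl on C5 upper face, formyl on C11 lower face)
Conditions: Dess–Martin periodinane, CH2Cl2, rt
Reagents that add atoms: none
Why: Double Dess–Martin oxidation. It is placed after step 6 because a 2-acylcyclobutanol would fragment by retro-aldol, as the intermediates of the de Mayo reaction do.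

Step 9
Reactants: 11
Product: 14 tricyclic enone (C1=C2, C3=O; copaene-type skeleton with C8=C9), via C5-epimeric keto aldehyde 12 (not isolated), via aldol 13 (not isolated)
Conditions: NaOMe (0.3 equiv), MeOH, rt to 50 °C
Reagents that add atoms: none
Why: Intramolecular aldol condensation (Robinson-type cyclodehydration, 6-(enolendo)-exo-trig). Methoxide epimerises C5 through the more substituted enolate; only the epimer with the acetyl group on the lower face can reach the non-enolisable aldehyde, and E1cB dehydration makes the closure irreversible. C5 is thereby fixed with H on the upper face.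

Step 10
Reactants: 14
Product: 16 β-hydroxy ketone (C1–OH on the face next to C6–H), via boronate 15 (not isolated)
Conditions: CuCl (5 mol%), (R,S)-Josiphos (5 mol%), NaOt-Bu (10 mol%), B2pin2, MeOH, THF, rt; then NaBO3·4H2O, THF/H2O
Reagents that add atoms: bis(pinacolato)diboron, CC1(C)OB(OC1(C)C)B2OC(C)(C)C(C)(C)O2; sodium perborate, [Na+].[O-]OB=O
Why: Copper-catalysed asymmetric conjugate borylation of a cyclic enone, then oxidation of the C–B bond with retention. The two faces of C1 are flanked alike by C6–H and C10–H, so the ligand, not the substrate, sets C1; the trisubstituted alkene is inert.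

Step 11
Reactants: 16
Product: 17 C1 tert-butyldimethylsilyl ether of 16
Conditions: TBSOTf, 2,6-lutidine, CH2Cl2, −78 °C
Reagents that add atoms: tert-butyldimethylsilyl trifluoromethanesulfonate, CC(C)(C)[Si](C)(C)OS(=O)(=O)C(F)(F)F
Why: Standard silylation of a β-hydroxy ketone at low temperature; it blocks retro-aldol opening in the next step.

Step 12
Reactants: 17; 18 2-bromopropene
Product: 20 C3 isopropenyl carbinol trimethylsilyl ether (isopropenyl on the face next to C10–H), via lithium alkoxide 19 (not isolated)
Conditions: 18, t-BuLi (2 equiv), Et2O, −78 °C; add 17 in THF, −78 °C; then TMSCl, −78 °C to rt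
Reagents that add atoms: chlorotrimethylsilane, C[Si](C)(C)Cl
Why: Bromine–lithium exchange, then 1,2-addition of the alkenyllithium to the ketone anti to the 1,3-related silyloxy group; the tertiary alkoxide is trapped at once. The C3 configuration is of no consequence because C3 becomes a carbonyl in step 15.

Step 13
Reactants: 20
Product: 21 tertiary alcohol (2-hydroxyprop-2-yl on C3, ring oxygen as trimethylsilyl ether)
Conditions: Co(acac)2 (20 mol%), PhSiH3, O2 (1 atm), THF, rt
Reagents that add atoms: dioxygen, O=O
Why: Mukaiyama hydration; hydrogen-atom transfer to the terminal CH2 gives the tertiary radical, which is oxygenated with Markovnikov selectivity. The unhindered 1,1-disubstituted alkene reacts faster than the trisubstituted ring alkene.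

Step 14
Reactants: 21
Product: 22 enone (C7=O) with C3–OSiMe3 and free C4–OH, the substrate of the key step
Conditions: Rh2(cap)4 (dirhodium tetracaprolactamate, 1 mol%), t-BuOOH, K2CO3, CH2Cl2, rt
Reagents that add atoms: tert-butyl hydroperoxide, CC(C)(C)OO
Why: Allylic oxidation of a cyclic trisubstituted alkene to the enone, the α-pinene to verbenone pattern. C7 is the only allylic methylene; the vinylic methyl is less reactive and the bridgehead C10–H cannot give a conjugated radical.

Step 15
Reactants: 22
Product: 23 ring-enlarged diketone (seven-membered ring, C3=O, C4 gem-dimethyl bonded to C5, C1–OTBS)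
Conditions: BF3·OEt2, CH2Cl2, −78 °C to −30 °C; aq. NaHCO3
Reagents that add atoms: none
Why: BF3 binds the only free hydroxyl (on C4) and ionises this tertiary centre; the C3–C5 bond then shifts to C4 while the lone pair of the silylated ring oxygen forms the C3 oxocarbenium ion, which loses the trimethylsilyl group to give the ketone. The closest known reaction type is the pinacol/semipinacol ring expansion of 1-(2-hydroxyprop-2-yl)cycloalkanol derivatives to 2,2-dimethylcycloalkanones. The seven-membered ring is not closed end to end but arises by ring enlargement, a 1,2-alkyl shift that inserts C4 into the C3–C5 bond of the six-membered ring. No stereocentre is created: C5 migrates with retention, C3 becomes sp2, and C1, C6, C10 and C11 are untouched. Three selectivities are needed: ionisation only at C4, migration of C5 rather than C2, and shift rather than proton loss. The silyl cap on O3 keeps the ring carbinol from ionising to a cyclobutylcarbinyl cation that would tear the four-membered ring. C5 is secondary, whereas C2 is primary and deactivated by the β-silyloxy group on C1. Low temperature, a non-basic medium and the oxygen push favour the shift, and the enone installed in step 14 is inert to the Lewis acid where a pinene-type alkene would not be.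

Step 16
Reactants: 23
Product: 24 β-hydroxy ketone (C1–OH, C3=O)
Conditions: HF·pyridine, pyridine, THF, 0 °C to rt
Reagents that add atoms: none
Why: Buffered fluoride desilylation; acidic rather than basic conditions avoid retro-aldol or elimination of the β-hydroxy ketone.

Step 17
Reactants: 24; 25 3-methylbut-2-enal
Product: 26 C1 3-methylbut-2-enoate with free C3 hydroxyl trans to O1
Conditions: SmI2 (30 mol%), THF, −10 °C
Reagents that add atoms: none
Why: Evans–Tishchenko reduction: the samarium alkoxide (trivalent samarium formed in the flask) adds to the aldehyde, and the hemiacetal hydrogen is delivered to C3 through a six-membered transition state on the face of O1. This gives the 1,3-anti arrangement and leaves the acyl group on O1, so C3 is set by C1 and the senecioate is installed without an acylation that could deconjugate it.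

Step 18
Reactants: 26; 27 3-methylbutanoyl chloride
Product: 28 the target diester
Conditions: DMAP (cat.), pyridine, CH2Cl2, 0 °C to rt
Reagents that add atoms: none
Why: DMAP-catalysed acylation of the remaining hindered secondary hydroxyl; the trans-1,3 arrangement disfavours acyl migration.

## Compound list

1 | (R)-(−)-carvone | CC1=CC[C@H](CC1=O)C(C)=C | starting material
2 | acetaldehyde | CC=O | starting material
3 | lithium aldolate of 1 and 2 (arm trans to isopropenyl) | CC1=CC[C@@H](C(C)=C)[C@H]([C@@H](C)O[Li])C1=O | intermediate (not isolated)
4 | (5R,6R)-6-[(1R)-1-(triethylsilyloxy)ethyl]carvone | CC1=CC[C@@H](C(C)=C)[C@H]([C@@H](C)O[Si](CC)(CC)CC)C1=O | intermediate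
5 | 8,9-epoxide of 4 (both epimers at the epoxide carbon) | CC1=CC[C@@H](C2(C)CO2)[C@H]([C@@H](C)O[Si](CC)(CC)CC)C1=O | intermediate
6 | bicyclic diol: bridgehead OH, C11 CH3 upper and CH2OH lower, C5 silyloxyethyl arm upper | C[C@@H](O[Si](CC)(CC)CC)[C@H]1[C@H]2CC=C(C)[C@]1(O)[C@@]2(C)CO | intermediate
7 | bis(triethylsilyl) ether with free bridgehead OH | C[C@@H](O[Si](CC)(CC)CC)[C@H]1[C@H]2CC=C(C)[C@]1(O)[C@@]2(C)CO[Si](CC)(CC)CC | intermediate
8 | bridgehead methyl oxalate | C[C@@H](O[Si](CC)(CC)CC)[C@H]1[C@H]2CC=C(C)[C@]1(OC(=O)C(=O)OC)[C@@]2(C)CO[Si](CC)(CC)CC | intermediate
9 | deoxygenated bis(triethylsilyl) ether | C[C@@H](O[Si](CC)(CC)CC)[C@H]1[C@H]2CC=C(C)[C@@H]1[C@@]2(C)CO[Si](CC)(CC)CC | intermediate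
10 | diol | C[C@@H](O)[C@H]1[C@H]2CC=C(C)[C@@H]1[C@@]2(C)CO | intermediate
11 | keto aldehyde, acetyl on upper face of C5 | CC(=O)[C@H]1[C@H]2CC=C(C)[C@@H]1[C@@]2(C)C=O | intermediate
12 | C5 epimer of 11, acetyl on lower face | CC(=O)[C@@H]1[C@H]2CC=C(C)[C@@H]1[C@@]2(C)C=O | intermediate (not isolated)
13 | tricyclic aldol (either C1 epimer) | OC1CC(=O)[C@@H]2[C@H]3CC=C(C)[C@@H]2[C@]31C | intermediate (not isolated)
14 | tricyclic enone (C1=C2, C3=O, C8=C9) | C1=CC(=O)[C@@H]2[C@H]3CC=C(C)[C@@H]2[C@]31C | intermediate
15 | C1 pinacol boronate of the saturated ketone | CC1(C)OB(OC1(C)C)[C@@H]2CC(=O)[C@@H]3[C@H]4CC=C(C)[C@@H]3[C@]42C | intermediate (not isolated)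
16 | β-hydroxy ketone, C1–OH on the face next to C6–H | O[C@@H]1CC(=O)[C@@H]2[C@H]3CC=C(C)[C@@H]2[C@]31C | intermediate
17 | C1 tert-butyldimethylsilyl ether of 16 | CC(C)(C)[Si](C)(C)O[C@@H]1CC(=O)[C@@H]2[C@H]3CC=C(C)[C@@H]2[C@]31C | intermediate
18 | 2-bromopropene | CC(Br)=C | starting material
19 | lithium alkoxide of the isopropenyl adduct | CC(C)(C)[Si](C)(C)O[C@@H]1C[C@@](O[Li])(C(C)=C)[C@@H]2[C@H]3CC=C(C)[C@@H]2[C@]31C | intermediate (not isolated)
20 | C3 isopropenyl carbinol trimethylsilyl ether | CC(C)(C)[Si](C)(C)O[C@@H]1C[C@@](O[Si](C)(C)C)(C(C)=C)[C@@H]2[C@H]3CC=C(C)[C@@H]2[C@]31C | intermediate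
21 | C3 (2-hydroxyprop-2-yl) carbinol trimethylsilyl ether, ring alkene | CC(C)(C)[Si](C)(C)O[C@@H]1C[C@@](O[Si](C)(C)C)(C(C)(C)O)[C@@H]2[C@H]3CC=C(C)[C@@H]2[C@]31C | intermediate
22 | enone with C3–OSiMe3 and C4–OH (key-step substrate) | CC(C)(C)[Si](C)(C)O[C@@H]1C[C@@](O[Si](C)(C)C)(C(C)(C)O)[C@@H]2[C@H]3C(=O)C=C(C)[C@@H]2[C@]31C | intermediate
23 | ring-enlarged diketone with C1–OTBS (key-step product) | CC(C)(C)[Si](C)(C)O[C@@H]1CC(=O)C(C)(C)[C@@H]2[C@H]3C(=O)C=C(C)[C@@H]2[C@]31C | intermediate
24 | β-hydroxy ketone (C1–OH, C3=O) | O[C@@H]1CC(=O)C(C)(C)[C@@H]2[C@H]3C(=O)C=C(C)[C@@H]2[C@]31C | intermediate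
25 | 3-methylbut-2-enal | CC(C)=CC=O | starting material
26 | C1 3-methylbut-2-enoate, C3 alcohol (trans) | CC(C)=CC(=O)O[C@@H]1C[C@@H](O)C(C)(C)[C@@H]2[C@H]3C(=O)C=C(C)[C@@H]2[C@]31C | intermediate
27 | 3-methylbutanoyl chloride | CC(C)CC(Cl)=O | starting material
28 | target diester | CC(C)=CC(=O)O[C@@H]1C[C@@H](OC(=O)CC(C)C)C(C)(C)[C@@H]2[C@H]3C(=O)C=C(C)[C@@H]2[C@]31C | target

## Step count and least certain steps

Total: 18 steps. Longest linear sequence: 18 steps from (R)-carvone.

**Step 15 (key step).** The most likely failure is proton loss from the C4 cation back to an isopropenyl compound. If the trimethylsilyl cap is lost first, the ring carbinol C3 may ionise instead; its cation is a cyclobutylcarbinyl cation that rearranges the four-membered ring. The fallback creates the cationic centre from a leaving group that exists only on the exocyclic carbon and is activated without acid. It sets out from 17. Addition of 2-lithio-2-(methylseleno)propane (from 2,2-bis(methylseleno)propane and n-BuLi) gives the β-hydroxy selenide F1. AgBF4 on alumina in CH2Cl2 removes the selenium group as its silver salt and induces the same 1,2-shift, giving the ring-enlarged ketone F2, which still carries the ring alkene. Allylic oxidation under the conditions of step 14 brings the fallback back to the route at 23.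

**Step 3.** The most likely failure is the wrong orientation at the new quaternary carbon C11. If the two titanium alkoxides repel rather than share a bridged face, the titanoxymethyl group takes the upper position and the methyl the lower one, which is useless. The fallback gives the radical carbon two oxygenated arms and decides afterwards which becomes the methyl group. It sets out from 4.
- Ene-type chlorination of the isopropenyl methyl (Ca(OCl)2, solid CO2, CH2Cl2/H2O) gives the allylic chloride F3.
- Cesium pivalate in DMF gives the pivalate F4.
- mCPBA gives the epoxide F5.
- Cp2TiCl closes the cyclobutanol F6, in which the hydroxymethyl group from the epoxide is on the upper face and the pivaloyloxymethyl group on the lower face.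
- MsCl/Et3N gives the primary mesylate F7.
- LiEt3BH in refluxing THF displaces the mesylate by hydride (upper CH3) and cleaves the pivalate (lower CH2OH). An ionic reduction is chosen because a radical at this carbon would be a fast-opening cyclobutylcarbinyl radical.

This brings the fallback back to the route at 6.

**Step 9.** The most likely failure is that epimerisation at C5 is slower than base-induced degradation of the neopentyl aldehyde, so the reactive epimer is never populated enough to cyclise. The fallback separates epimerisation from ring closure and drives it with a trap. It sets out from 11.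
- Selective reduction of the aldehyde (NaBH4, MeOH/CH2Cl2, −78 °C) gives the keto alcohol F8.
- NaOMe in MeOH equilibrates C5; only the lower-face epimer can close to the bridged cyclic hemiketal F9, which drains the equilibrium.
- Dess–Martin oxidation of the small open-chain portion of F9 gives the keto aldehyde 12 with the correct C5 configuration.
- Kinetic enolisation of the methyl ketone (LiHMDS, THF, −78 °C) closes the aldol 13.
- Brief treatment with NaOMe dehydrates 13.

This brings the fallback back to the route at 14.

**Step 10.** The most likely failure is poor facial selectivity or low conversion at the β-carbon, which is attached to a quaternary centre and gets no help from the symmetric cage. The fallback replaces boron by oxygen as the nucleophile under amine catalysis. It sets out from 14. Asymmetric nucleophilic epoxidation (9-amino-9-deoxy-epi-quinine trifluoroacetate, aqueous H2O2, dioxane; the pseudoenantiomeric catalyst if the sense requires it) gives the epoxy ketone F10. Reductive cleavage of the Cα–O bond ((PhSe)2, NaBH4, EtOH, AcOH) brings the fallback back to the route at 16.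

**Step 17.** The most likely failure is consumption of the unsaturated aldehyde by samarium-mediated coupling, or retro-aldol opening of 24 on the Lewis-acidic metal before hydride transfer. The fallback uses a robust aromatic aldehyde and exchanges the ester afterwards. It sets out from 24.
- Evans–Tishchenko reduction with 4-nitrobenzaldehyde (SmI2 cat., THF) gives the 4-nitrobenzoate F11 with the free trans C3 hydroxyl.
- Acylation with 27 (DMAP, pyridine) gives the mixed diester F12.
- Selective methanolysis of the activated aryl ester (NaN3, MeOH, 40 °C) gives the hydroxy isovalerate F13.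
- Acylation with 3-methylbut-2-enoyl chloride in pyridine at 0 °C, without stronger base, installs the senecioate.

This brings the fallback back to the route at 28.

## Further compounds

F1 | step 15 | β-hydroxy selenide from 17 | CC(C)(C)[Si](C)(C)O[C@@H]1C[C@@](O)(C(C)(C)[Se]C)[C@@H]2[C@H]3CC=C(C)[C@@H]2[C@]31C
F2 | step 15 | ring-enlarged ketone with ring alkene | CC(C)(C)[Si](C)(C)O[C@@H]1CC(=O)C(C)(C)[C@@H]2[C@H]3CC=C(C)[C@@H]2[C@]31C
F3 | step 3 | allylic chloride of 4 | CC1=CC[C@@H](C(=C)CCl)[C@H]([C@@H](C)O[Si](CC)(CC)CC)C1=O
F4 | step 3 | allylic pivalate | CC1=CC[C@@H](C(=C)COC(=O)C(C)(C)C)[C@H]([C@@H](C)O[Si](CC)(CC)CC)C1=O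
F5 | step 3 | epoxide of the allylic pivalate (both epimers) | CC1=CC[C@@H](C2(COC(=O)C(C)(C)C)CO2)[C@H]([C@@H](C)O[Si](CC)(CC)CC)C1=O
F6 | step 3 | cyclobutanol with upper CH2OH and lower CH2OPiv | C[C@@H](O[Si](CC)(CC)CC)[C@H]1[C@H]2CC=C(C)[C@]1(O)[C@@]2(CO)COC(=O)C(C)(C)C
F7 | step 3 | primary mesylate of F6 | C[C@@H](O[Si](CC)(CC)CC)[C@H]1[C@H]2CC=C(C)[C@]1(O)[C@@]2(COS(C)(=O)=O)COC(=O)C(C)(C)C
F8 | step 9 | keto alcohol | CC(=O)[C@H]1[C@H]2CC=C(C)[C@@H]1[C@@]2(C)CO
F9 | step 9 | bridged cyclic hemiketal | C1OC(C)(O)[C@@H]2[C@H]3CC=C(C)[C@@H]2[C@]31C
F10 | step 10 | epoxy ketone | O1[C@@H]2[C@H]1C(=O)[C@@H]3[C@H]4CC=C(C)[C@@H]3[C@]42C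
F11 | step 17 | C1 4-nitrobenzoate, C3 alcohol | O=C(O[C@@H]1C[C@@H](O)C(C)(C)[C@@H]2[C@H]3C(=O)C=C(C)[C@@H]2[C@]31C)c4ccc(cc4)[N+](=O)[O-]
F12 | step 17 | C1 4-nitrobenzoate, C3 3-methylbutanoate | O=C(O[C@@H]1C[C@@H](OC(=O)CC(C)C)C(C)(C)[C@@H]2[C@H]3C(=O)C=C(C)[C@@H]2[C@]31C)c4ccc(cc4)[N+](=O)[O-]
F13 | step 17 | C1 alcohol, C3 3-methylbutanoate | O[C@@H]1C[C@@H](OC(=O)CC(C)C)C(C)(C)[C@@H]2[C@H]3C(=O)C=C(C)[C@@H]2[C@]31C
A1 | alternative 1 | bridgehead cyclobutanol with hydroxymethyl and 2-methylbut-3-en-2-yl arms | C=CC(C)(C)[C@@H]1[C@H]2CC=C(C)[C@]1(O)[C@@]2(C)CO
A2 | alternative 2 | methyl bicyclo[4.1.1]octane-7-carboxylate with masked acetyl group | CC(C)(C)[Si](C)(C)O[C@@H]1C[C@@H](OCc2ccc(OC)cc2)C(C)(C)[C@@H]2[C@@H](C(=O)OC)[C@@]1(C)[C@H]2C3(C)OCCO3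
A3 | alternative 3 | tricyclic alkene with C3 isovalerate and free C1 hydroxyl | O[C@@H]1C[C@@H](OC(=O)CC(C)C)C(C)(C)[C@@H]2[C@H]3CC=C(C)[C@@H]2[C@]31C
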